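E is born from X in a single step and afterwards eaten by L, so for beta and epsilon we need a birth share and a survival.

- beta: X 0.020 M; Q 2.3 mM (held); time 2.0 h
- epsilon: X 0.020 M; Q 2.3 mM (held); time 4.0 h

    X → E (k1 = 0.013 /min)
    X + L → X.L (k2 = 32 /M/min)
    X + L → Z (k3 = 0.33 /M/min)
    Z ⇌ G (K4 = 4.0, k4 = 0.0018 /min)
    Q ⇌ L, rate k5*(csat - [L]) (k5 = 0.33 /min, csat = 2.3 mM)
    L + E → L.E (k6 = 3.1 /M/min)

* which of the two there is more of at the end, beta (E / X.L)
* which of the two there is more of at the end, epsilon (E / X.L)
* final E, as a percentage of the X charged, in beta
* final E, as a percentage of the X charged, in epsilon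

We keep a ledger of X, the limiting reagent, and follow one molecule to its fork. It turns into E with constant 0.013 /min, or it takes L with constant 32 /M/min times [L], the dissolved concentration. The gas feeds L in proportion to the gap below 2.3 mM, while X takes L up. Setting supply equal to uptake gives [L] and the chance of E at the two ends of the life of X:

X at its charge: [L] = 0.782 mM, chance of E 34.2 %

limit of little X: [L] = 2.3 mM, chance of E 15.0 %

Here 1.94 is the uptake of L by the charged X relative to the transfer coefficient, and 5.66 is the pull of saturated L relative to the step to E. Averaging the chance over every molecule of X with these two gives: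

share to E: 25.4 %, taken by L: 74.6 %

So a quarter of X enters the E column. Of what L takes, 1.02 % goes to Z and the rest to X.L, which puts X.L ahead of E in both flasks.

The second entry is E's loss. With [L] at 2.3 mM, E decays in a pseudo-first-order way. We call κ = 0.00713 /min the erosion rate of E at saturation; it gives a half-life of 1.62 h. Dating E's birth at the starting life of X, 26.3 min, we commit to:

beta: 13.0 %

epsilon: 5.54 %

The forecast named X.L in beta and X.L in epsilon, with E at 13.5 % and 5.8 %, a little above our figures, holding that “L sits near saturation and slowly eats E”.

The simulation gives E 14.6 % against X.L 72.2 % in beta, and E 6.29 % against X.L 72.3 % in epsilon, so E stands above our reckoning in beta.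

In epsilon, the step X → E has >99.9 % of its turnover behind it at 2.00 h, while at 4.00 h E has a half-life of 1.6 h on the path to L.E. Between beta's reading and epsilon's, κ gives a surviving fraction of 0.425, and the two readings give 0.431. Epsilon's flask read at 2.5 h is reckoned from beta's 14.6 % as 11.8 %, and it holds 11.8 %.

All constants were drawn at random within sensible limits; what happens was integrated by code.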